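Begin with slowness: before asking how much target a flask holds, ask how long its partner lasts.

common to all: starting material 0.050 M

| flask | partner | second substrate | temperature | remark | time |
|---|---|---|---|---|---|
| green | 0.25 equiv | 1 equiv | −5 °C | run made earlier |  |
| larch | 0.500 equiv | 1.00 equiv | −5 °C |  | 10 min |
| elm | 0.500 equiv | 1.00 equiv | −35 °C |  | 10 min |
| cedar | 0.500 equiv | 1.00 equiv | 25 °C |  | 10 min |

green run (percent of the starting material charged)

| time / min | target / % | starting material / % |
|---|---|---|
| 0.167 | 2.7 | 96.8 |
| 0.500 | 4.2 | 92.6 |
| 0.833 | 6.0 | 89.0 |
| 1.33 | 11.2 | 83.9 |
| 2.00 | 14.6 | 81.6 |
| 2.50 | 14.3 | 78.5 |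
| 3.00 | 15.8 | 76.4 |

(scatter of a reading: 1 percentage point)

- the earlier runs do not show what temperature does; that part of a forecast is a guess

- which flask leads in amount of target, in percent of the starting material charged ("all alike" within 1.5 percentage points) (larch / elm / cedar / all alike)
- how much target is there at the end, in percent of the starting material charged: larch
- how much target is there at the end, in percent of the starting material charged: elm
- how much target is there at the end, in percent of the starting material charged: cedar

Read the green run at 0.833 min. Starting material stands at 89.0%, a loss of 11 percentage points that carries a scatter of 1 point. Count one partner per starting material lost and take the rate as proportional to [partner]. Then divide the partner charge by this early rate: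

early rate = 0.132 min⁻¹ of the charge

τ = 0.25 / early rate = 1.89 min

Call τ the partner clock, the time in which the partner, as limiting reagent, decays by a factor e at the early rate. It is the lifetime of a pseudo-first-order decay, so with [starting material] and temperature held, a larger partner charge raises the rate and leaves τ as it is.

Larch starts twice as fast as the green run:

start rate = 0.264 min⁻¹

Two things slow it. Falling [partner] gives a factor at the end of:

exp(−t/τ) = 0.00504

Falling [starting material], counted one per partner, gives 0.500 with the whole partner charge used, so in this count partner is the stronger brake. The time 10 min holds 5.29 clocks, so the summed rate comes close to the partner charge: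

loss = 0.500 × (1 − exp(−t/τ)) = 49.7%

The green run's last reading gives 0.669 target per starting material lost, so my reckoning for larch is 33.3%. For elm and cedar the clock needs a temperature factor, which the earlier runs do not show.

The forecast names larch, with 29% for larch, 11% for elm and 26% for cedar, where it expects the same ceiling but “selectivity and target survival are probably worse”. For larch its figure is lower than mine.

Larch leads, as forecast, with 22.5%, against 19.5% in elm and 1.72% in cedar. With the loss of target to isomer of the product struck out, larch gives 30.3%. The clock 1.89 min put the partner left in larch at 0.504% of its charge at 10 min, and the flask holds 0.572%.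

    starting material + partner → target (k = 1.40 M⁻¹ s⁻¹, Ea = 42.0 kJ mol⁻¹)
    second substrate + partner → second product (k = 0.840 M⁻¹ s⁻¹, Ea = 59.0 kJ mol⁻¹)
    starting material + second substrate → cross product (k = 0.140 M⁻¹ s⁻¹, Ea = 65.0 kJ mol⁻¹)
    target ⇌ isomer of the product (K = 12.0, k = 0.0190 s⁻¹, Ea = 77.0 kJ mol⁻¹, ΔH = −40.0 kJ mol⁻¹)
    starting material + target → side product (k = 0.160 M⁻¹ s⁻¹, Ea = 53.0 kJ mol⁻¹)
    (constants at 25 °C)

Take the neighbour of cedar charged with 0.020 M of starting material, with equivalents and time held. Partner goes by two steps there, to target and to second product, and second substrate is charged at 1.00 equiv, so its start clock at 25 °C is one over the sum of the two constants times 0.020 M, which gives 0.372 min. The time 10 min then holds 26.9 of these start clocks, so expect no partner at the end, and the computed flask holds partner 0%, starting material 25.1% and target 1.95%.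

(Readings and results were generated by integration with made-up constants.)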